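**Retrosynthetic overview**
- Target ⇐ global deprotection; the 4‑hydroxystyryl arm comes from a Heck reaction of 4‑iodophenol with a C6‑vinyl group, installed by sterically controlled Ir C–H borylation/Suzuki vinylation at the only unhindered arene C–H.
- Central benzene ring ⇐ dehydrogenative aromatisation of a 3,5,6,7‑tetrahydrobenzofuran‑4‑one (the C4–OH is the former ketone).
- Key step: dihydrofuran ring (C3–C3a, then C2–O1) ⇐ Mn(III) oxidative radical [3+2] annulation of cyclohexane‑1,3‑dione with a silyl‑protected oxyresveratrol‑type stilbene. It sets the 2,3‑trans relationship but gives a racemate; the enantiomer is selected by separating diastereomeric camphanates.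
- Stilbene ⇐ Heck coupling of a 4‑bromo and a 5‑vinyl resorcinol bis‑silyl ether, both made from resorcinol.
- Ring order: two resorcinol rings (bought) → dihydrofuran ring (radical step) → central benzene ring (aromatisation).

Assumption: racemic compounds 9–11 are written with the (2S,3S) enantiomer drawn; TIPSO = triisopropylsilyloxy.

**Step 1**
Reactants: 1 resorcinol
Product: 2 1,3-bis(TIPSO)benzene
Conditions: TIPSCl (2.2 equiv), imidazole, DMF, rt
Reagents that add atoms: triisopropylsilyl chloride, CC(C)[Si](Cl)(C(C)C)C(C)C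
Why: Standard O‑silylation of both phenols; the bulky, base‑stable TIPS ethers keep the rings electron‑rich and later shield all ortho C–H bonds.

**Step 2**
Reactants: 2 1,3-bis(TIPSO)benzene; 3 vinyl bromide
Product: 5 1,3-bis(TIPSO)-5-vinylbenzene, via arylboronate 4 (not isolated)
Conditions: [Ir(OMe)(cod)]2 (1.5 mol%), dtbpy, B2pin2 (1 equiv), THF, 80 °C; evaporate; Pd(dppf)Cl2, 3 (1 M in THF, 3 equiv), aq K3PO4, THF, 60 °C, sealed
Reagents that add atoms: bis(pinacolato)diboron, CC1(C)OB(OC1(C)C)B1OC(C)(C)C(C)(C)O1 (its boryl group is in 4 only)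
Why: Sterically controlled Ir‑catalysed C–H borylation goes to C5, the only C–H not flanked by a TIPSO group, and the boronate is vinylated in the same pot by Suzuki–Miyaura coupling.

**Step 3**
Reactants: 2 1,3-bis(TIPSO)benzene
Product: 6 1-bromo-2,4-bis(TIPSO)benzene
Conditions: NBS (1.0 equiv), DMF, 0 °C → rt, dark
Reagents that add atoms: N‑bromosuccinimide, O=C1CCC(=O)N1Br
Why: Electrophilic aromatic bromination occurs para to one silyloxy group and ortho to the other (C4); C2 is blocked between two TIPSO groups and C5 is not activated.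

**Step 4**
Reactants: 5 1,3-bis(TIPSO)-5-vinylbenzene; 6 1-bromo-2,4-bis(TIPSO)benzene
Product: 7 (E)-1-[2,4-bis(TIPSO)phenyl]-2-[3,5-bis(TIPSO)phenyl]ethene
Conditions: Pd2(dba)3 (1.5 mol%), P(t‑Bu)3·HBF4 (6 mol%), Cy2NMe, dioxane, 90 °C
Reagents that add atoms: none
Why: Mizoroki–Heck coupling with a bulky electron‑rich phosphine, which handles the ortho‑substituted electron‑rich bromide, gives the E‑stilbene; alkene geometry is in any case irrelevant for step 5.

**Step 5 (key step)**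
Reactants: 7 (E)-1-[2,4-bis(TIPSO)phenyl]-2-[3,5-bis(TIPSO)phenyl]ethene; 8 cyclohexane-1,3-dione
Product: 9 rac-(2S,3S)-2-[2,4-bis(TIPSO)phenyl]-3-[3,5-bis(TIPSO)phenyl]-3,5,6,7-tetrahydro-1-benzofuran-4(2H)-one
Conditions: Mn(OAc)3·2H2O (2.5 equiv), 8 (2 equiv), AcOH/1,2‑dichloroethane 2:1, 70 °C, N2
Reagents that add atoms: none
Why: Mn(III)‑mediated oxidative free‑radical [3+2] annulation, known for 1,3‑diones with stilbenes: the electrophilic 2‑dionyl radical adds to the alkene carbon bearing the 3,5‑disiloxyphenyl ring (C3–C3a bond), leaving the benzylic radical on the carbon stabilised by the 2,4‑disiloxyphenyl ring; a second Mn(III) oxidises it to the cation, and the enol oxygen closes anti to the C3 aryl, so C2/C3 are set trans in one step (as a racemate).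

**Step 6**
Reactants: 9 rac-(2S,3S)-2-[2,4-bis(TIPSO)phenyl]-3-[3,5-bis(TIPSO)phenyl]-3,5,6,7-tetrahydro-1-benzofuran-4(2H)-one
Product: 11 rac-(2S,3S)-2-[2,4-bis(TIPSO)phenyl]-3-[3,5-bis(TIPSO)phenyl]-2,3-dihydro-1-benzofuran-4-ol, via dienone 10 (not isolated)
Conditions: LDA (1.2 equiv), THF, −78 °C; then PhS(Cl)=N‑t‑Bu (1.2 equiv), −78 °C → rt
Reagents that add atoms: none
Why: Mukaiyama dehydrogenation: kinetic α′‑deprotonation of the vinylogous ester at C5, then sulfinimidoyl chloride, gives the 5,6‑ene, whose keto form tautomerises at once to the phenol; C2 and C3 are not touched at −78 °C.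

**Step 7**
Reactants: 11 rac-(2S,3S)-2-[2,4-bis(TIPSO)phenyl]-3-[3,5-bis(TIPSO)phenyl]-2,3-dihydro-1-benzofuran-4-ol
Product: 12 (2S,3S)-2-[2,4-bis(TIPSO)phenyl]-3-[3,5-bis(TIPSO)phenyl]-2,3-dihydro-1-benzofuran-4-yl (1S,4R)-camphanate
Conditions: (1S)‑(−)‑camphanic chloride (1.2 equiv), Et3N, DMAP (cat.), CH2Cl2, 0 °C → rt; separate the two diastereomers on silica or by crystallisation; assign by X‑ray
Reagents that add atoms: (1S,4R)‑camphanic chloride, CC1(C)[C@@]2(C)CC[C@@]1(OC2=O)C(Cl)=O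
Why: DMAP‑catalysed acylation turns the enantiomers into diastereomeric esters (classical resolution, at most 50 %), with the auxiliary sitting next to C3; no stereocentre is formed or changed, the (2S,3S) series is selected here, and the bulky ester also blocks O–B‑directed ortho‑borylation in step 8.

**Step 8**
Reactants: 12 (2S,3S)-2-[2,4-bis(TIPSO)phenyl]-3-[3,5-bis(TIPSO)phenyl]-2,3-dihydro-1-benzofuran-4-yl (1S,4R)-camphanate; 3 vinyl bromide
Product: 14 (2S,3S)-2-[2,4-bis(TIPSO)phenyl]-3-[3,5-bis(TIPSO)phenyl]-6-vinyl-2,3-dihydro-1-benzofuran-4-yl (1S,4R)-camphanate, via C6-boronate 13 (not isolated)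
Conditions: [Ir(OMe)(cod)]2 (2.5 mol%), dtbpy, B2pin2 (1.2 equiv), THF, 80 °C; evaporate; Pd(dppf)Cl2, 3 (3 equiv), K3PO4 (2 equiv), THF/H2O 20:1, 45 °C
Reagents that add atoms: bis(pinacolato)diboron, CC1(C)OB(OC1(C)C)B1OC(C)(C)C(C)(C)O1 (its boryl group is in 13 only)
Why: Sterically controlled Ir C–H borylation picks C6–H, the only arene C–H in 12 with two hydrogen neighbours (C5 is next to the ester, C7 next to the ring oxygen, all others are flanked by TIPSO or aryl groups); the mild Suzuki–Miyaura vinylation should spare the hindered bridgehead ester.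

**Step 9**
Reactants: 14 (2S,3S)-2-[2,4-bis(TIPSO)phenyl]-3-[3,5-bis(TIPSO)phenyl]-6-vinyl-2,3-dihydro-1-benzofuran-4-yl (1S,4R)-camphanate; 15 4-iodophenol
Product: 16 (2S,3S)-2-[2,4-bis(TIPSO)phenyl]-3-[3,5-bis(TIPSO)phenyl]-6-[(E)-2-(4-hydroxyphenyl)ethenyl]-2,3-dihydro-1-benzofuran-4-yl (1S,4R)-camphanate
Conditions: Pd(OAc)2 (5 mol%), P(o‑tol)3 (10 mol%), Et3N, DMF, 85 °C
Reagents that add atoms: none
Why: Mizoroki–Heck arylation of the styrene by the aryl iodide gives the E‑stilbene; the free phenol is tolerated and the amine base leaves silyl ethers and ester intact.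

**Step 10**
Reactants: 16 (2S,3S)-2-[2,4-bis(TIPSO)phenyl]-3-[3,5-bis(TIPSO)phenyl]-6-[(E)-2-(4-hydroxyphenyl)ethenyl]-2,3-dihydro-1-benzofuran-4-yl (1S,4R)-camphanate
Product: 18 4-[(2S,3S)-3-(3,5-dihydroxyphenyl)-4-hydroxy-6-[(E)-2-(4-hydroxyphenyl)ethenyl]-2,3-dihydro-1-benzofuran-2-yl]benzene-1,3-diol (target), via diphenol 17 (not isolated)
Conditions: LiOH·H2O, degassed THF/MeOH/H2O, 0 °C → rt; then AcOH (excess), TBAF (8 equiv), THF, rt, Ar
Reagents that add atoms: none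
Why: Saponification of the aryl ester, then AcOH‑buffered fluoride desilylation, frees all six phenols without strong acid, which could ionise the C2–O bond or protonate the stilbene, and without reductant; C3 is inert and C2 stays in the favoured trans arrangement.

**Compound list**
1 | resorcinol | Oc1cccc(O)c1 | starting material
2 | 1,3-bis(TIPSO)benzene | c1cc(O[Si](C(C)C)(C(C)C)C(C)C)cc(O[Si](C(C)C)(C(C)C)C(C)C)c1 | intermediate
3 | vinyl bromide | C=CBr | starting material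
4 | 2-[3,5-bis(TIPSO)phenyl]-4,4,5,5-tetramethyl-1,3,2-dioxaborolane | CC1(C)OB(OC1(C)C)c1cc(O[Si](C(C)C)(C(C)C)C(C)C)cc(O[Si](C(C)C)(C(C)C)C(C)C)c1 | intermediate (not isolated)
5 | 1,3-bis(TIPSO)-5-vinylbenzene | C=Cc1cc(O[Si](C(C)C)(C(C)C)C(C)C)cc(O[Si](C(C)C)(C(C)C)C(C)C)c1 | intermediate
6 | 1-bromo-2,4-bis(TIPSO)benzene | Brc1ccc(O[Si](C(C)C)(C(C)C)C(C)C)cc1O[Si](C(C)C)(C(C)C)C(C)C | intermediate
7 | (E)-1-[2,4-bis(TIPSO)phenyl]-2-[3,5-bis(TIPSO)phenyl]ethene | CC(C)[Si](C(C)C)(C(C)C)Oc1ccc(/C=C/c2cc(O[Si](C(C)C)(C(C)C)C(C)C)cc(O[Si](C(C)C)(C(C)C)C(C)C)c2)c(O[Si](C(C)C)(C(C)C)C(C)C)c1 | intermediate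
8 | cyclohexane-1,3-dione | O=C1CCCC(=O)C1 | starting material
9 | rac-(2S,3S)-2-[2,4-bis(TIPSO)phenyl]-3-[3,5-bis(TIPSO)phenyl]-3,5,6,7-tetrahydro-1-benzofuran-4(2H)-one (trans, racemate) | O=C1CCCC2=C1[C@H](c1cc(O[Si](C(C)C)(C(C)C)C(C)C)cc(O[Si](C(C)C)(C(C)C)C(C)C)c1)[C@@H](c1ccc(O[Si](C(C)C)(C(C)C)C(C)C)cc1O[Si](C(C)C)(C(C)C)C(C)C)O2 | intermediate
10 | rac-(2S,3S)-2-[2,4-bis(TIPSO)phenyl]-3-[3,5-bis(TIPSO)phenyl]-2,3-dihydro-1-benzofuran-4(7H)-one (keto tautomer, racemate) | O=C1C=CCC2=C1[C@H](c1cc(O[Si](C(C)C)(C(C)C)C(C)C)cc(O[Si](C(C)C)(C(C)C)C(C)C)c1)[C@@H](c1ccc(O[Si](C(C)C)(C(C)C)C(C)C)cc1O[Si](C(C)C)(C(C)C)C(C)C)O2 | intermediate (not isolated)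
11 | rac-(2S,3S)-2-[2,4-bis(TIPSO)phenyl]-3-[3,5-bis(TIPSO)phenyl]-2,3-dihydro-1-benzofuran-4-ol (trans, racemate) | Oc1cccc2c1[C@H](c1cc(O[Si](C(C)C)(C(C)C)C(C)C)cc(O[Si](C(C)C)(C(C)C)C(C)C)c1)[C@@H](c1ccc(O[Si](C(C)C)(C(C)C)C(C)C)cc1O[Si](C(C)C)(C(C)C)C(C)C)O2 | intermediate
12 | (2S,3S)-2-[2,4-bis(TIPSO)phenyl]-3-[3,5-bis(TIPSO)phenyl]-2,3-dihydro-1-benzofuran-4-yl (1S,4R)-4,7,7-trimethyl-3-oxo-2-oxabicyclo[2.2.1]heptane-1-carboxylate | CC1(C)[C@@]2(C)CC[C@@]1(OC2=O)C(=O)Oc1cccc2c1[C@H](c1cc(O[Si](C(C)C)(C(C)C)C(C)C)cc(O[Si](C(C)C)(C(C)C)C(C)C)c1)[C@@H](c1ccc(O[Si](C(C)C)(C(C)C)C(C)C)cc1O[Si](C(C)C)(C(C)C)C(C)C)O2 | intermediate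
13 | 6-(4,4,5,5-tetramethyl-1,3,2-dioxaborolan-2-yl) derivative of 12 | CC1(C)[C@@]2(C)CC[C@@]1(OC2=O)C(=O)Oc1cc(B3OC(C)(C)C(C)(C)O3)cc2c1[C@H](c1cc(O[Si](C(C)C)(C(C)C)C(C)C)cc(O[Si](C(C)C)(C(C)C)C(C)C)c1)[C@@H](c1ccc(O[Si](C(C)C)(C(C)C)C(C)C)cc1O[Si](C(C)C)(C(C)C)C(C)C)O2 | intermediate (not isolated)
14 | 6-vinyl derivative of 12 | CC1(C)[C@@]2(C)CC[C@@]1(OC2=O)C(=O)Oc1cc(C=C)cc2c1[C@H](c1cc(O[Si](C(C)C)(C(C)C)C(C)C)cc(O[Si](C(C)C)(C(C)C)C(C)C)c1)[C@@H](c1ccc(O[Si](C(C)C)(C(C)C)C(C)C)cc1O[Si](C(C)C)(C(C)C)C(C)C)O2 | intermediate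
15 | 4-iodophenol | Oc1ccc(I)cc1 | starting material
16 | 6-[(E)-2-(4-hydroxyphenyl)ethenyl] derivative of 12 | CC1(C)[C@@]2(C)CC[C@@]1(OC2=O)C(=O)Oc1cc(/C=C/c3ccc(O)cc3)cc2c1[C@H](c1cc(O[Si](C(C)C)(C(C)C)C(C)C)cc(O[Si](C(C)C)(C(C)C)C(C)C)c1)[C@@H](c1ccc(O[Si](C(C)C)(C(C)C)C(C)C)cc1O[Si](C(C)C)(C(C)C)C(C)C)O2 | intermediate
17 | (2S,3S)-2-[2,4-bis(TIPSO)phenyl]-3-[3,5-bis(TIPSO)phenyl]-6-[(E)-2-(4-hydroxyphenyl)ethenyl]-2,3-dihydro-1-benzofuran-4-ol | Oc1cc(/C=C/c3ccc(O)cc3)cc2c1[C@H](c1cc(O[Si](C(C)C)(C(C)C)C(C)C)cc(O[Si](C(C)C)(C(C)C)C(C)C)c1)[C@@H](c1ccc(O[Si](C(C)C)(C(C)C)C(C)C)cc1O[Si](C(C)C)(C(C)C)C(C)C)O2 | intermediate (not isolated)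
18 | 4-[(2S,3S)-3-(3,5-dihydroxyphenyl)-4-hydroxy-6-[(E)-2-(4-hydroxyphenyl)ethenyl]-2,3-dihydro-1-benzofuran-2-yl]benzene-1,3-diol | Oc1ccc(/C=C/c2cc(O)c3c(c2)O[C@H](c2ccc(O)cc2O)[C@H]3c2cc(O)cc(O)c2)cc1 | target

**Totals:** 10 steps; longest linear sequence 9 (steps 1, 2, 4, 5, 6, 7, 8, 9, 10).

**Steps most likely to fail**

Step 5 (radical annulation). The risks are incomplete regiocontrol of the radical addition, loss of a silyl group from the silyloxybenzyl cation, and over‑oxidation of the electron‑rich stilbene in hot acetic acid. The fallback sets out from 8: oxidise it with PhI(OAc)2 (Na2CO3, MeOH/H2O, 0 °C) to the iodonium ylide 2-(phenyl-λ3-iodanylidene)cyclohexane-1,3-dione F1. F1 then reacts with stilbene 7 under blue‑LED irradiation (or with 5 mol% Cu(acac)2 in DCE at 60 °C) in a stepwise [3+2] with the same regiochemistry and trans outcome. This needs no stoichiometric metal oxidant and no acid, and the route is rejoined at 9.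

Step 7 (resolution). The two camphanates may not separate on silica or by crystallisation. The fallback sets out from 11: resolve the racemic phenol itself by preparative SFC on a chiral stationary phase (amylose tris(3,5‑dimethylphenylcarbamate), CO2/i‑PrOH) to obtain the enantiopure phenol (2S,3S)-2-[2,4-bis(TIPSO)phenyl]-3-[3,5-bis(TIPSO)phenyl]-2,3-dihydro-1-benzofuran-4-ol F2. F2 is then acylated with camphanic chloride as in step 7, now only as a protecting group whose known configuration confirms the assignment by X‑ray; the route is rejoined at 12.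

Step 8 (borylation/vinylation). C7–H next to the ring oxygen may compete in the borylation. In the Suzuki stage the risks are protodeboronation or ester hydrolysis under aqueous base, and handling of gaseous vinyl bromide. The fallback addresses only the Suzuki stage, not the borylation site selectivity. It sets out from boronate 13 (isolated after the borylation stage) and from 15: couple 15 with potassium vinyltrifluoroborate (PdCl2(dppf), Cs2CO3, THF/H2O, 70 °C) to give 4-vinylphenol F3, used fresh. A base‑free oxidative Heck reaction of 13 with F3 (Pd(OAc)2, 2,9‑dimethyl‑1,10‑phenanthroline, O2, DMF, 50 °C) gives the E‑stilbene directly; the route is rejoined at 16, bypassing 14 and step 9.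

**Further compounds**
F1 | step 5 | 2-(phenyl-λ3-iodanylidene)cyclohexane-1,3-dione (iodonium ylide) | [O-]C1=C([I+]c2ccccc2)C(=O)CCC1
F2 | step 7 | (2S,3S)-2-[2,4-bis(TIPSO)phenyl]-3-[3,5-bis(TIPSO)phenyl]-2,3-dihydro-1-benzofuran-4-ol (single enantiomer) | Oc1cccc2c1[C@H](c1cc(O[Si](C(C)C)(C(C)C)C(C)C)cc(O[Si](C(C)C)(C(C)C)C(C)C)c1)[C@@H](c1ccc(O[Si](C(C)C)(C(C)C)C(C)C)cc1O[Si](C(C)C)(C(C)C)C(C)C)O2
F3 | step 8 | 4-vinylphenol | C=Cc1ccc(O)cc1
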